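**Retrosynthetic overview**
- The target is reached from its bis-benzyl ether (primary and terminal secondary hydroxyls) by one neutral hydrogenolysis.
- The only ring, the benzene ring, is closed last in the skeleton-building sequence. In the 2,4-dihydroxy-6-alkylbenzoate the ester-bearing C1 lies between oxygenated C2 and alkylated C6, so C1 and C6 are taken as the two alkyne carbons of a hex-2-ynoate ester. C2–C5, with O2 and O4, come from the dimedone-derived 1,3-bis(trimethylsilyloxy)diene by [4+2] cycloaddition and loss of 2-methylpropene, forming C1–C2 and C5–C6.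
- The acyclic ynoate tetraester is made by esterifying a (5R)-5-hydroxyhex-2-ynoate with the arm acid. The hydroxy-ynoate comes from the lithiated propiolate of methyl (S)-3-hydroxybutanoate and (R)-propylene oxide.
- The arm acid comes from (S)-benzyl glycidyl ether (vinyl Grignard opening), esterification with (S)-3-(benzyloxy)butanoic acid, then ozonolysis and Pinnick oxidation.
- All four stereocentres are bought (chiral pool) and are never part of a bond-forming event.

Key step: step 12

Remark on the chemistry: both aliphatic hydroxyls are carried as benzyl ethers, so that a single neutral hydrogenolysis ends the route and acyl migration onto the primary hydroxyl is avoided. Benzoate numbering: C1 bears the ester, C2 and C4 the hydroxyls, C6 the side chain.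

**Route**

Step 1
Reactants: 1 methyl (S)-3-hydroxybutanoate
Product: 2 methyl (3S)-3-(benzyloxy)butanoate
Conditions: BnOC(=NH)CCl3, TfOH (cat.), cyclohexane/CH2Cl2, 0 °C to rt
Reagents that add atoms: benzyl 2,2,2-trichloroacetimidate, ClC(Cl)(Cl)C(=N)OCc1ccccc1
Why: Acid-catalysed O-benzylation with the trichloroacetimidate needs no base, so the β-hydroxy ester should neither eliminate nor undergo retro-aldol cleavage, and the stereocentre is retained because its C–O bond is untouched.

Step 2
Reactants: 2 methyl (3S)-3-(benzyloxy)butanoate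
Product: 3 (3S)-3-(benzyloxy)butanoic acid
Conditions: LiOH, THF/H2O, 0 °C to rt; then 1 M HCl
Reagents that add atoms: lithium hydroxide, [Li+].[OH-]
Why: Saponification of the unhindered methyl ester is fast at 0 °C, and benzyloxide is too poor a leaving group for E1cB loss, so the stereocentre is unaffected.

Step 3
Reactants: 4 (S)-benzyl glycidyl ether
Product: 5 (2S)-1-(benzyloxy)pent-4-en-2-ol
Conditions: CH2=CHMgBr, CuI (10 mol%), THF, −40 to 0 °C
Reagents that add atoms: vinylmagnesium bromide, C=C[Mg]Br
Why: Copper-catalysed Grignard opening of a terminal epoxide proceeds by SN2 attack at the unsubstituted CH2, so the carbinol stereocentre of 4 is carried into 5 unchanged.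

Step 4
Reactants: 5 (2S)-1-(benzyloxy)pent-4-en-2-ol; 3 (3S)-3-(benzyloxy)butanoic acid
Product: 6 (2S)-1-(benzyloxy)pent-4-en-2-yl (3S)-3-(benzyloxy)butanoate
Conditions: DCC, DMAP (cat.), CH2Cl2, 0 °C to rt
Reagents that add atoms: none
Why: Steglich esterification (carbodiimide activation, DMAP acyl transfer) should acylate the secondary alcohol with the unhindered acid without touching either stereocentre.

Step 5
Reactants: 6 (2S)-1-(benzyloxy)pent-4-en-2-yl (3S)-3-(benzyloxy)butanoate
Product: 7 (2S)-1-(benzyloxy)-4-oxobutan-2-yl (3S)-3-(benzyloxy)butanoate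
Conditions: O3, CH2Cl2, −78 °C, stopped at first blue colour; PPh3, −78 °C to rt; used crude
Reagents that add atoms: ozone, [O-][O+]=O
Why: Ozonolysis of the terminal alkene with reductive work-up (Criegee mechanism) should give the aldehyde, since the benzyl ethers react much more slowly at −78 °C, and the crude β-acyloxy aldehyde is used at once to avoid elimination on silica.

Step 6
Reactants: 7 (2S)-1-(benzyloxy)-4-oxobutan-2-yl (3S)-3-(benzyloxy)butanoate
Product: 8 (3S)-4-(benzyloxy)-3-{[(3S)-3-(benzyloxy)butanoyl]oxy}butanoic acid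
Conditions: NaClO2, NaH2PO4, 2-methyl-2-butene, t-BuOH/H2O, 0 °C to rt
Reagents that add atoms: sodium chlorite, [Na+].[O-]Cl=O
Why: Pinnick oxidation converts the aldehyde into the acid at about pH 4, where the β-acyloxy group should not eliminate and the esters and benzyl ethers are stable.

Step 7
Reactants: 9 propiolic acid; 1 methyl (S)-3-hydroxybutanoate
Product: 10 methyl (3S)-3-(prop-2-ynoyloxy)butanoate
Conditions: DCC, DMAP (5 mol%), CH2Cl2, −20 to 0 °C
Reagents that add atoms: none
Why: Steglich esterification at low temperature with little DMAP limits conjugate addition to the propiolate, and the alcohol stereocentre is retained because only its O–H bond reacts.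

Step 8
Reactants: 10 methyl (3S)-3-(prop-2-ynoyloxy)butanoate; 11 (R)-propylene oxide
Product: 13 methyl (3S)-3-{[(5R)-5-hydroxyhex-2-ynoyl]oxy}butanoate, via lithium acetylide 12 (not isolated)
Conditions: LiN(SiMe3)2 (1.0 equiv), THF, −78 °C; BF3·OEt2; then 11 (excess), −78 °C; aq. NH4Cl
Reagents that add atoms: none
Why: Yamaguchi–Hirao alkynylation: the acetylenic C–H is far more acidic than the ester α-CH2 and should be lithiated selectively at −78 °C, and the BF3-activated epoxide is opened by SN2 attack at its CH2 terminus, so the (R) centre of 11 is retained and the linear δ-hydroxy ynoate cannot lactonise.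

Step 9
Reactants: 13 methyl (3S)-3-{[(5R)-5-hydroxyhex-2-ynoyl]oxy}butanoate; 8 (3S)-4-(benzyloxy)-3-{[(3S)-3-(benzyloxy)butanoyl]oxy}butanoic acid
Product: 14 methyl (3S)-3-{[(5R)-5-({(3S)-4-(benzyloxy)-3-[(3S)-3-(benzyloxy)butanoyloxy]butanoyl}oxy)hex-2-ynoyl]oxy}butanoate
Conditions: DCC, DMAP (cat.), CH2Cl2, 0 °C
Reagents that add atoms: none
Why: Steglich esterification at 0 °C with catalytic DMAP should join the unhindered acid to the secondary homopropargylic alcohol, with all four stereocentres as spectators.

Step 10
Reactants: 15 dimedone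
Product: 16 5,5-dimethyl-3-(trimethylsilyloxy)cyclohex-2-en-1-one
Conditions: Me3SiCl, Et3N, Et2O, rt
Reagents that add atoms: chlorotrimethylsilane, C[Si](C)(C)Cl
Why: O-silylation of the enol form of the cyclic β-diketone gives the vinylogous silyl ester.

Step 11
Reactants: 16 5,5-dimethyl-3-(trimethylsilyloxy)cyclohex-2-en-1-one
Product: 18 5,5-dimethyl-1,3-bis(trimethylsilyloxy)cyclohexa-1,3-diene, via lithium dienolate 17 (not isolated)
Conditions: LiN(iPr)2, THF, −78 °C; Me3SiCl, −78 °C to rt; distilled and used fresh
Reagents that add atoms: chlorotrimethylsilane, C[Si](C)(C)Cl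
Why: Kinetic deprotonation of the vinylogous ester at the α′-CH2 gives the cross-conjugated enolate, which is O-silylated to the 1,3-bis(silyloxy)-1,3-diene.

Step 12
Reactants: 14 methyl (3S)-3-{[(5R)-5-({(3S)-4-(benzyloxy)-3-[(3S)-3-(benzyloxy)butanoyloxy]butanoyl}oxy)hex-2-ynoyl]oxy}butanoate; 18 5,5-dimethyl-1,3-bis(trimethylsilyloxy)cyclohexa-1,3-diene
Product: 21 (2S)-4-methoxy-4-oxobutan-2-yl 2-[(2R)-2-({(3S)-4-(benzyloxy)-3-[(3S)-3-(benzyloxy)butanoyloxy]butanoyl}oxy)propyl]-4,6-dihydroxybenzoate, via bicyclooctadiene cycloadduct 19 (not isolated), via bis(trimethylsilyl) arene 20 (not isolated)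
Conditions: 18 (4 equiv), PhMe (minimal), sealed tube, 150 °C; then 1 M HCl, THF, 0 °C
Reagents that add atoms: none
Why: The electron-rich diene 18 and the electron-poor ynoate 14 should combine in a concerted, asynchronous thermal [4+2] cycloaddition to the bicyclo[2.2.2]octa-2,5-diene 19, whose CH2–CMe2 bridge is then expelled as 2-methylpropene in a retro-[4+2] driven by aromatisation; this is the Alder–Rickert reaction, the known route from alkynoates and 1,3-bis(silyloxy)cyclohexa-1,3-dienes to 6-substituted 2,4-dihydroxybenzoates. The benzene ring is closed by the intermolecular cycloaddition itself, which forms C1–C2 and C5–C6 in one event, the other four ring carbons and both phenolic oxygens coming from the diene. No stereocentre is created in the product: the two bridgehead centres of 19 are erased on cycloreversion and the four carbinol centres are spectators. The step needs regioselectivity, which polarity matching should secure: the unsubstituted diene terminus (diene C4), which receives the donor effect of both silyloxy groups, bonds to the electrophilic β-carbon of the ynoate, and the silyloxy-bearing terminus (diene C1) bonds to the α-carbon, so the ester lands between O2 and the side chain. It also needs chemoselectivity, which the neutral, base-free conditions and the absence of free hydroxyl groups should provide, so the aliphatic esters and β-acyloxy units survive. The labile aryl trimethylsilyl ethers of 20 are hydrolysed in the acidic work-up.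

Step 13
Reactants: 21 (2S)-4-methoxy-4-oxobutan-2-yl 2-[(2R)-2-({(3S)-4-(benzyloxy)-3-[(3S)-3-(benzyloxy)butanoyloxy]butanoyl}oxy)propyl]-4,6-dihydroxybenzoate
Product: 22 target
Conditions: H2 (1 atm), 10% Pd/C, EtOAc, rt
Reagents that add atoms: none
Why: Palladium-catalysed hydrogenolysis should cleave both benzylic C–O bonds under neutral conditions, leaving the esters, the arene and all stereocentres untouched and avoiding acyl migration onto the liberated primary hydroxyl.

**Compound list**

1 | methyl (S)-3-hydroxybutanoate | COC(=O)C[C@H](C)O | starting material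
2 | methyl (3S)-3-(benzyloxy)butanoate | COC(=O)C[C@H](C)OCc1ccccc1 | intermediate
3 | (3S)-3-(benzyloxy)butanoic acid | OC(=O)C[C@H](C)OCc1ccccc1 | intermediate
4 | (S)-benzyl glycidyl ether, (2S)-2-[(benzyloxy)methyl]oxirane | C(OCc1ccccc1)[C@@H]1CO1 | starting material
5 | (2S)-1-(benzyloxy)pent-4-en-2-ol | C=CC[C@@H](COCc1ccccc1)O | intermediate
6 | (2S)-1-(benzyloxy)pent-4-en-2-yl (3S)-3-(benzyloxy)butanoate | C=CC[C@@H](COCc1ccccc1)OC(=O)C[C@H](C)OCc1ccccc1 | intermediate
7 | (2S)-1-(benzyloxy)-4-oxobutan-2-yl (3S)-3-(benzyloxy)butanoate | O=CC[C@@H](COCc1ccccc1)OC(=O)C[C@H](C)OCc1ccccc1 | intermediate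
8 | (3S)-4-(benzyloxy)-3-{[(3S)-3-(benzyloxy)butanoyl]oxy}butanoic acid | OC(=O)C[C@@H](COCc1ccccc1)OC(=O)C[C@H](C)OCc1ccccc1 | intermediate
9 | propiolic acid | C#CC(=O)O | starting material
10 | methyl (3S)-3-(prop-2-ynoyloxy)butanoate | COC(=O)C[C@H](C)OC(=O)C#C | intermediate
11 | (R)-propylene oxide | C[C@@H]1CO1 | starting material
12 | lithium acetylide of 10 | COC(=O)C[C@H](C)OC(=O)C#C[Li] | intermediate (not isolated)
13 | methyl (3S)-3-{[(5R)-5-hydroxyhex-2-ynoyl]oxy}butanoate | COC(=O)C[C@H](C)OC(=O)C#CC[C@@H](C)O | intermediate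
14 | methyl (3S)-3-{[(5R)-5-({(3S)-4-(benzyloxy)-3-[(3S)-3-(benzyloxy)butanoyloxy]butanoyl}oxy)hex-2-ynoyl]oxy}butanoate | COC(=O)C[C@H](C)OC(=O)C#CC[C@@H](C)OC(=O)C[C@@H](COCc1ccccc1)OC(=O)C[C@H](C)OCc1ccccc1 | intermediate (key-step precursor)
15 | dimedone | CC1(C)CC(=O)CC(=O)C1 | starting material
16 | 5,5-dimethyl-3-(trimethylsilyloxy)cyclohex-2-en-1-one | CC1(C)CC(=O)C=C(O[Si](C)(C)C)C1 | intermediate
17 | lithium 5,5-dimethyl-3-(trimethylsilyloxy)cyclohexa-1,3-dien-1-olate | [Li]OC1=CC(C)(C)CC(O[Si](C)(C)C)=C1 | intermediate (not isolated)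
18 | 5,5-dimethyl-1,3-bis(trimethylsilyloxy)cyclohexa-1,3-diene | C[Si](C)(C)OC1=CC(O[Si](C)(C)C)=CC(C)(C)C1 | intermediate
19 | bicyclo[2.2.2]octa-2,5-diene cycloadduct of 14 and 18 (bridgehead C–OSiMe3 and C–H, CH2–CMe2 bridge; mixture of bridgehead diastereomers) | COC(=O)C[C@H](C)OC(=O)C1=C(C[C@@H](C)OC(=O)C[C@@H](COCc2ccccc2)OC(=O)C[C@H](C)OCc2ccccc2)C2C(O[Si](C)(C)C)=CC1(O[Si](C)(C)C)CC2(C)C | intermediate (not isolated)
20 | 2,4-bis(trimethylsilyloxy) arene corresponding to 21 | COC(=O)C[C@H](C)OC(=O)c1c(O[Si](C)(C)C)cc(O[Si](C)(C)C)cc1C[C@@H](C)OC(=O)C[C@@H](COCc2ccccc2)OC(=O)C[C@H](C)OCc2ccccc2 | intermediate (not isolated)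
21 | (2S)-4-methoxy-4-oxobutan-2-yl 2-[(2R)-2-({(3S)-4-(benzyloxy)-3-[(3S)-3-(benzyloxy)butanoyloxy]butanoyl}oxy)propyl]-4,6-dihydroxybenzoate | COC(=O)C[C@H](C)OC(=O)c1c(O)cc(O)cc1C[C@@H](C)OC(=O)C[C@@H](COCc2ccccc2)OC(=O)C[C@H](C)OCc2ccccc2 | intermediate (key-step product)
22 | target | COC(=O)C[C@H](C)OC(=O)c1c(O)cc(O)cc1C[C@@H](C)OC(=O)C[C@@H](CO)OC(=O)C[C@H](C)O | target

**Step count**

Total: 13 steps. Longest linear sequence: 8 steps (steps 1, 2, 4, 5, 6, 9, 12, 13, from methyl (S)-3-hydroxybutanoate).

**Steps most likely to fail**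

1. Step 12. The cycloaddition may be slow at the diene terminus next to the quaternary carbon. Thermal degradation of the ynoate (propargyl–allenyl isomerisation with loss of the δ-acyloxy group) or adventitious hydrolysis of the diene could then outrun ring formation. The fallback keeps the same two ring bonds but changes the partner and the aromatisation mode. It sets out from 14, which would be heated in toluene at 80–110 °C with the acyclic 1-methoxy-1,3-bis(trimethylsilyloxy)buta-1,3-diene (C=C(O[Si](C)(C)C)C=C(OC)O[Si](C)(C)C), whose nucleophilic terminus is an unhindered CH2. The same polarity matching should give the cyclohexa-1,4-diene ketal adduct F1, which aromatises by 1,4-elimination of methanol instead of cycloreversion to give 20. The same acidic work-up then returns the route at 21.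

2. Step 8. Deprotonation α to the methyl ester with E1cB loss of the propiolate, or decay of the lithium alkynoate before the epoxide is opened, could erode the alkynylation. The fallback postpones the β-acyloxy ester until after the strong-base step. It sets out from 11, which would be opened by lithiated tert-butyl propiolate (n-BuLi, THF, −78 °C; BF3·OEt2) to give tert-butyl (5R)-5-hydroxyhex-2-ynoate F2. Steglich esterification of F2 with acid 8 would give the tert-butyl ynoate diester F3. CF3CO2H in CH2Cl2 at 0 °C, which spares benzyl ethers and alkyl esters, would then release the ynoic acid F4. Steglich esterification of F4 with alcohol 1 returns the route at 14.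

3. Step 9. Activation of the β-acyloxy acid may trigger β-elimination of the acyloxy group (through a ketene or an enolised acyl-pyridinium), and DMAP may isomerise the δ-oxygenated ynoate. The fallback activates the alcohol instead of the acid. It sets out from 10, which would be carried through the step 8 protocol with (S)-propylene oxide (C[C@H]1CO1) to give the C5-epimeric alkynol methyl (3S)-3-{[(5S)-5-hydroxyhex-2-ynoyl]oxy}butanoate F5. A Mitsunobu reaction of F5 with acid 8 (PPh3, diisopropyl azodicarboxylate, toluene, 0 °C) would form the C5–O bond by SN2 displacement with inversion, returning the route at 14 with the (5R) configuration.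

**Further compounds**

F1 | step 12 | cyclohexa-1,4-diene ketal adduct of 14 and 1-methoxy-1,3-bis(trimethylsilyloxy)buta-1,3-diene (ketal carbon unassigned) | COC(=O)C[C@H](C)OC(=O)C1=C(C[C@@H](C)OC(=O)C[C@@H](COCc2ccccc2)OC(=O)C[C@H](C)OCc2ccccc2)CC(O[Si](C)(C)C)=CC1(OC)O[Si](C)(C)C
F2 | step 8 | tert-butyl (5R)-5-hydroxyhex-2-ynoate | CC(C)(C)OC(=O)C#CC[C@@H](C)O
F3 | step 8 | tert-butyl (5R)-5-({(3S)-4-(benzyloxy)-3-[(3S)-3-(benzyloxy)butanoyloxy]butanoyl}oxy)hex-2-ynoate | CC(C)(C)OC(=O)C#CC[C@@H](C)OC(=O)C[C@@H](COCc1ccccc1)OC(=O)C[C@H](C)OCc1ccccc1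
F4 | step 8 | (5R)-5-({(3S)-4-(benzyloxy)-3-[(3S)-3-(benzyloxy)butanoyloxy]butanoyl}oxy)hex-2-ynoic acid | OC(=O)C#CC[C@@H](C)OC(=O)C[C@@H](COCc1ccccc1)OC(=O)C[C@H](C)OCc1ccccc1
F5 | step 9 | methyl (3S)-3-{[(5S)-5-hydroxyhex-2-ynoyl]oxy}butanoate | COC(=O)C[C@H](C)OC(=O)C#CC[C@H](C)O
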